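## Retrosynthetic overview

1. The (R)-lactol comes from lipase alcoholysis of its (R)-acetate, which comes from a lipase dynamic kinetic resolution of the racemic lactol, so the labile centre is set last.
2. The racemic lactol comes from a 3-methoxyphthalide (pseudo-ester) depsidone, made by seven-membered lactonisation of a diaryl ether hydroxy acid.
3. The diaryl ether comes from an Ullmann C–O coupling of a ring A salicylate phenol with a ring B ortho-bromo aldehyde.
4. Ring B comes from aromatisation of a cyclohexane-1,3-dione built by intermolecular Michael addition of dimethyl malonate to an acetal-bearing enone and Dieckmann closure; this C–C bond brings in the future lactol carbon at the aldehyde level. The enone comes from an HWE olefination; ring A comes from commercial methyl 2,4-dihydroxy-3,6-dimethylbenzoate.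
5. Ring order: ring B carbocycle, (ring A bought), diaryl ether, phthalide lactol ring, seven-membered depsidone lactone.

Assumption: the lactol carbon is a hemiacetal that can epimerise through the open formyl acid, so the (R) centre is set only in the last two steps and the product is isolated cold and kept as a solid.

## Route

Step 1
Reactants: 1 diethyl (2-oxobutyl)phosphonate; 2 2,2-dimethoxyacetaldehyde (60 wt% in water)
Product: 3 (E)-6,6-dimethoxyhex-4-en-3-one
Conditions: K2CO3 (1.5 equiv), H2O–THF, 0 °C → rt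
Reagents that add atoms: none
Why: Horner–Wadsworth–Emmons olefination of a stabilised β-ketophosphonate with a non-enolisable aldehyde runs in aqueous carbonate and gives the (E)-enone.

Step 2
Reactants: 3 (E)-6,6-dimethoxyhex-4-en-3-one; 4 dimethyl malonate
Product: 6 methyl 6-(dimethoxymethyl)-3-methyl-2,4-dioxocyclohexane-1-carboxylate, via Michael adduct 5 (not isolated)
Conditions: NaOMe (1.1 equiv), MeOH, 0 °C → reflux; AcOH to pH 5, 0 °C
Reagents that add atoms: none
Why: The malonate anion adds 1,4 to the enone (intermolecular Michael addition, the key C–C bond) and the ethyl ketone enolate then closes the ring on a malonate ester (Dieckmann/Claisen condensation); the acetal is inert to methoxide and the sp3 stereocentres vanish on aromatisation.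

Step 3
Reactants: 6 methyl 6-(dimethoxymethyl)-3-methyl-2,4-dioxocyclohexane-1-carboxylate
Product: 9 methyl 6-formyl-2,4-dihydroxy-3-methylbenzoate, via bromo dione 7 (not isolated), via aryl dimethyl acetal 8 (not isolated)
Conditions: Br2 (1.05 equiv), Li2CO3 (1.5 equiv), DMF, 0 °C → 80 °C; then 1 M HCl–THF, rt
Reagents that add atoms: bromine, BrBr (its bromine atom sits only in 7); water, O (formyl oxygen of 9)
Why: Halogenative aromatisation (α-bromination of the enolised dione, then vinylogous dehydrobromination in carbonate-buffered DMF) gives the resorcinol ester, and the acetal is hydrolysed only afterwards so the aldehyde oxidation level is kept.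

Step 4
Reactants: 9 methyl 6-formyl-2,4-dihydroxy-3-methylbenzoate
Product: 10 methyl 3-bromo-2-formyl-4,6-dihydroxy-5-methylbenzoate
Conditions: NBS (1.05 equiv), MeCN, 0 °C
Reagents that add atoms: N-bromosuccinimide, O=C1CCC(=O)N1Br
Why: Electrophilic aromatic bromination can only occur at the single free ring position, which is ortho and para to the two hydroxyls.

Step 5
Reactants: 10 methyl 3-bromo-2-formyl-4,6-dihydroxy-5-methylbenzoate
Product: 11 methyl 2,4-bis(benzyloxy)-5-bromo-6-formyl-3-methylbenzoate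
Conditions: BnBr (2.5 equiv), K2CO3 (3 equiv), DMF, 60 °C
Reagents that add atoms: benzyl bromide, BrCc1ccccc1
Why: Williamson etherification in warm DMF benzylates both phenoxides, the chelated one included, while ester and aldehyde are inert.

Step 6
Reactants: 12 methyl 2,4-dihydroxy-3,6-dimethylbenzoate
Product: 13 methyl 2-hydroxy-4-methoxy-3,6-dimethylbenzoate
Conditions: MeI (1.1 equiv), K2CO3 (1.1 equiv), acetone, reflux
Reagents that add atoms: iodomethane, CI
Why: Williamson methylation is selective for the 4-OH because the 2-OH is deactivated by its hydrogen bond to the ester carbonyl.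

Step 7
Reactants: 13 methyl 2-hydroxy-4-methoxy-3,6-dimethylbenzoate
Product: 14 2-hydroxy-4-methoxy-3,6-dimethylbenzoic acid
Conditions: KOH, DMSO–H2O, 80 °C; then cold 2 M HCl
Reagents that add atoms: potassium hydroxide, [K+].[OH-]
Why: Saponification of the hindered salicylate ester needs hot KOH in aqueous DMSO, and cold acidification avoids decarboxylation.

Step 8
Reactants: 14 2-hydroxy-4-methoxy-3,6-dimethylbenzoic acid
Product: 15 benzyl 2-hydroxy-4-methoxy-3,6-dimethylbenzoate
Conditions: BnBr (1.05 equiv), KHCO3, DMF, rt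
Reagents that add atoms: benzyl bromide, BrCc1ccccc1
Why: Bicarbonate deprotonates only the carboxylic acid, so SN2 O-alkylation gives the benzyl ester and leaves the chelated phenol free.

Step 9
Reactants: 11 methyl 2,4-bis(benzyloxy)-5-bromo-6-formyl-3-methylbenzoate; 15 benzyl 2-hydroxy-4-methoxy-3,6-dimethylbenzoate
Product: 16 benzyl 2-[4,6-bis(benzyloxy)-2-formyl-3-(methoxycarbonyl)-5-methylphenoxy]-4-methoxy-3,6-dimethylbenzoate
Conditions: CuI (20 mol%), picolinic acid (40 mol%), K3PO4 (2 equiv), DMSO, 90 °C, Ar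
Reagents that add atoms: none
Why: Ullmann-type copper-catalysed C–O coupling, in which the bromide is activated by its ortho-formyl group, the picolinic acid system suits ortho-substituted partners, and 15 carries the only free OH.

Step 10
Reactants: 16 benzyl 2-[4,6-bis(benzyloxy)-2-formyl-3-(methoxycarbonyl)-5-methylphenoxy]-4-methoxy-3,6-dimethylbenzoate
Product: 17 benzyl 2-{[5,7-bis(benzyloxy)-3-hydroxy-6-methyl-1-oxo-1,3-dihydro-2-benzofuran-4-yl]oxy}-4-methoxy-3,6-dimethylbenzoate (racemic lactol)
Conditions: LiOH (1.5 equiv), THF–H2O, 0 °C; then 1 M HCl to pH 3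
Reagents that add atoms: lithium hydroxide, [Li+].[OH-]
Why: Neighbouring-group-assisted saponification (hydroxide adds to the aldehyde and the hydrate anion attacks the adjacent methyl ester) gives the 3-hydroxyphthalide as a racemate, while the di-ortho-substituted benzyl ester is untouched.

Step 11
Reactants: 17 benzyl 2-{[5,7-bis(benzyloxy)-3-hydroxy-6-methyl-1-oxo-1,3-dihydro-2-benzofuran-4-yl]oxy}-4-methoxy-3,6-dimethylbenzoate
Product: 18 benzyl 2-{[5,7-bis(benzyloxy)-3-methoxy-6-methyl-1-oxo-1,3-dihydro-2-benzofuran-4-yl]oxy}-4-methoxy-3,6-dimethylbenzoate (racemic)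
Conditions: TsOH (10 mol%), MeOH–CH2Cl2, rt
Reagents that add atoms: methanol, CO
Why: Acid-catalysed pseudo-ester formation (cyclic acetalisation through the acyloxycarbenium ion) is fast for a 3-hydroxyphthalide, whereas the hindered benzyl ester and the benzyl ethers do not react; the acetal carbon stays racemic and is reset later.

Step 12
Reactants: 18 benzyl 2-{[5,7-bis(benzyloxy)-3-methoxy-6-methyl-1-oxo-1,3-dihydro-2-benzofuran-4-yl]oxy}-4-methoxy-3,6-dimethylbenzoate
Product: 19 2-[(5,7-dihydroxy-3-methoxy-6-methyl-1-oxo-1,3-dihydro-2-benzofuran-4-yl)oxy]-4-methoxy-3,6-dimethylbenzoic acid (racemic)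
Conditions: H2 (1 atm), Pd/C (10 wt%), EtOAc–THF, rt
Reagents that add atoms: none
Why: Catalytic hydrogenolysis removes the two benzyl ethers and the benzyl ester under neutral conditions that leave the methoxyphthalide acetal, the diaryl ether and the aryl methyl ether intact.

Step 13
Reactants: 19 2-[(5,7-dihydroxy-3-methoxy-6-methyl-1-oxo-1,3-dihydro-2-benzofuran-4-yl)oxy]-4-methoxy-3,6-dimethylbenzoic acid
Product: 20 4-hydroxy-1,10-dimethoxy-5,8,11-trimethyl-1H,7H-isobenzofuro[4,5-b][1,4]benzodioxepine-3,7-dione (racemic)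
Conditions: DCC (1.2 equiv), DMAP (10 mol%), CH2Cl2–THF (5 mM), 0 °C → rt
Reagents that add atoms: none
Why: Steglich-type carbodiimide lactonisation, in which the activated ring A acid is captured by the only phenol within reach (ortho to the ether bridge) to close the seven-membered depsidone lactone at high dilution.

Step 14
Reactants: 20 4-hydroxy-1,10-dimethoxy-5,8,11-trimethyl-1H,7H-isobenzofuro[4,5-b][1,4]benzodioxepine-3,7-dione
Product: 21 1,4-dihydroxy-10-methoxy-5,8,11-trimethyl-1H,7H-isobenzofuro[4,5-b][1,4]benzodioxepine-3,7-dione (racemic lactol)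
Conditions: 2 M HCl–1,4-dioxane (1:3), 50 °C
Reagents that add atoms: water, O
Why: Acid-catalysed acetal hydrolysis of the pseudo-ester gives the lactol, while the sterically shielded depsidone aryl ester resists acid hydrolysis.

Step 15
Reactants: 21 1,4-dihydroxy-10-methoxy-5,8,11-trimethyl-1H,7H-isobenzofuro[4,5-b][1,4]benzodioxepine-3,7-dione (racemic)
Product: 22 (1R)-4-hydroxy-10-methoxy-5,8,11-trimethyl-3,7-dioxo-1H,3H,7H-isobenzofuro[4,5-b][1,4]benzodioxepin-1-yl acetate
Conditions: Burkholderia cepacia lipase (Amano PS, immobilised), vinyl acetate (5 equiv), Et3N (5 mol%), toluene–THF, 35 °C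
Reagents that add atoms: vinyl acetate, CC(=O)OC=C
Why: Lipase-catalysed dynamic kinetic resolution by irreversible transesterification, in which the lactol enantiomers interconvert through the open formyl acid while the enzyme acylates only one of them; the Kazlauskas model predicts the (R)-acetate, to be confirmed by chiral HPLC and X-ray.

Step 16
Reactants: 22 (1R)-4-hydroxy-10-methoxy-5,8,11-trimethyl-3,7-dioxo-1H,3H,7H-isobenzofuro[4,5-b][1,4]benzodioxepin-1-yl acetate
Product: 23 (1R)-1,4-dihydroxy-10-methoxy-5,8,11-trimethyl-1H,7H-isobenzofuro[4,5-b][1,4]benzodioxepine-3,7-dione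
Conditions: same lipase, n-BuOH (5 equiv), MTBE–THF, 5 °C; filter, evaporate cold, crystallise at once
Reagents that add atoms: none
Why: Lipase-catalysed alcoholysis breaks only the acyl C–O bond, so the bond at the stereocentre is untouched and the (R)-lactol is released with retention under neutral, cold, base-free conditions that limit ring–chain racemisation.

## Compound list

1 | diethyl (2-oxobutyl)phosphonate | CCC(=O)CP(=O)(OCC)OCC | starting material
2 | 2,2-dimethoxyacetaldehyde | COC(OC)C=O | starting material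
3 | (E)-6,6-dimethoxyhex-4-en-3-one | CCC(=O)/C=C/C(OC)OC | intermediate
4 | dimethyl malonate | COC(=O)CC(=O)OC | starting material
5 | dimethyl 2-(1,1-dimethoxy-4-oxohexan-2-yl)propanedioate (racemic Michael adduct) | COC(=O)C(C(=O)OC)C(CC(=O)CC)C(OC)OC | intermediate
6 | methyl 6-(dimethoxymethyl)-3-methyl-2,4-dioxocyclohexane-1-carboxylate (mixture of diastereomers and enol tautomers) | COC(=O)C1C(=O)C(C)C(=O)CC1C(OC)OC | intermediate
7 | methyl 3-bromo-6-(dimethoxymethyl)-3-methyl-2,4-dioxocyclohexane-1-carboxylate (stereoisomer mixture) | COC(=O)C1C(=O)C(C)(Br)C(=O)CC1C(OC)OC | intermediate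
8 | methyl 6-(dimethoxymethyl)-2,4-dihydroxy-3-methylbenzoate | COC(=O)c1c(O)c(C)c(O)cc1C(OC)OC | intermediate
9 | methyl 6-formyl-2,4-dihydroxy-3-methylbenzoate | COC(=O)c1c(O)c(C)c(O)cc1C=O | intermediate
10 | methyl 3-bromo-2-formyl-4,6-dihydroxy-5-methylbenzoate | COC(=O)c1c(O)c(C)c(O)c(Br)c1C=O | intermediate
11 | methyl 2,4-bis(benzyloxy)-5-bromo-6-formyl-3-methylbenzoate | COC(=O)c1c(OCc2ccccc2)c(C)c(OCc2ccccc2)c(Br)c1C=O | intermediate
12 | methyl 2,4-dihydroxy-3,6-dimethylbenzoate | COC(=O)c1c(C)cc(O)c(C)c1O | starting material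
13 | methyl 2-hydroxy-4-methoxy-3,6-dimethylbenzoate | COC(=O)c1c(C)cc(OC)c(C)c1O | intermediate
14 | 2-hydroxy-4-methoxy-3,6-dimethylbenzoic acid | OC(=O)c1c(C)cc(OC)c(C)c1O | intermediate
15 | benzyl 2-hydroxy-4-methoxy-3,6-dimethylbenzoate | O=C(OCc1ccccc1)c1c(C)cc(OC)c(C)c1O | intermediate
16 | benzyl 2-[4,6-bis(benzyloxy)-2-formyl-3-(methoxycarbonyl)-5-methylphenoxy]-4-methoxy-3,6-dimethylbenzoate | COc1cc(C)c(C(=O)OCc2ccccc2)c(Oc2c(OCc3ccccc3)c(C)c(OCc3ccccc3)c(C(=O)OC)c2C=O)c1C | intermediate
17 | benzyl 2-{[5,7-bis(benzyloxy)-3-hydroxy-6-methyl-1-oxo-1,3-dihydro-2-benzofuran-4-yl]oxy}-4-methoxy-3,6-dimethylbenzoate (racemic) | COc1cc(C)c(C(=O)OCc2ccccc2)c(Oc2c(OCc3ccccc3)c(C)c(OCc3ccccc3)c3c2C(O)OC3=O)c1C | intermediate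
18 | benzyl 2-{[5,7-bis(benzyloxy)-3-methoxy-6-methyl-1-oxo-1,3-dihydro-2-benzofuran-4-yl]oxy}-4-methoxy-3,6-dimethylbenzoate (racemic) | COc1cc(C)c(C(=O)OCc2ccccc2)c(Oc2c(OCc3ccccc3)c(C)c(OCc3ccccc3)c3c2C(OC)OC3=O)c1C | intermediate
19 | 2-[(5,7-dihydroxy-3-methoxy-6-methyl-1-oxo-1,3-dihydro-2-benzofuran-4-yl)oxy]-4-methoxy-3,6-dimethylbenzoic acid (racemic) | COc1cc(C)c(C(=O)O)c(Oc2c(O)c(C)c(O)c3c2C(OC)OC3=O)c1C | intermediate
20 | 4-hydroxy-1,10-dimethoxy-5,8,11-trimethyl-1H,7H-isobenzofuro[4,5-b][1,4]benzodioxepine-3,7-dione (racemic; depsidone with the lactol as its methyl acetal) | COc1cc(C)c2c(c1C)Oc1c(c(C)c(O)c3c1C(OC)OC3=O)OC2=O | intermediate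
21 | 1,4-dihydroxy-10-methoxy-5,8,11-trimethyl-1H,7H-isobenzofuro[4,5-b][1,4]benzodioxepine-3,7-dione (racemic lactol) | COc1cc(C)c2c(c1C)Oc1c(c(C)c(O)c3c1C(O)OC3=O)OC2=O | intermediate
22 | (1R)-4-hydroxy-10-methoxy-5,8,11-trimethyl-3,7-dioxo-1H,3H,7H-isobenzofuro[4,5-b][1,4]benzodioxepin-1-yl acetate | COc1cc(C)c2c(c1C)Oc1c(c(C)c(O)c3c1[C@H](OC(C)=O)OC3=O)OC2=O | intermediate
23 | (1R)-1,4-dihydroxy-10-methoxy-5,8,11-trimethyl-1H,7H-isobenzofuro[4,5-b][1,4]benzodioxepine-3,7-dione (lactol carbon R) | COc1cc(C)c2c(c1C)Oc1c(c(C)c(O)c3c1[C@H](O)OC3=O)OC2=O | target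

## Step count and risks

Total steps: 16. Longest linear sequence: 13 (steps 1–5 and 9–16); the ring A branch (steps 6–8) is 3 steps.

Steps most likely to fail:

Step 9 (Ullmann coupling to a tetra-ortho-substituted diaryl ether; the yield may be low). The fallback sets out from 15 and 10 and comes back at 21. It makes the two C–O bonds in the opposite order, so that the hindered ether is closed intramolecularly. Phenol 15 is benzylated (BnBr, K2CO3, DMF, 60 °C) to benzyl 2-(benzyloxy)-4-methoxy-3,6-dimethylbenzoate F1, and this is saponified (KOH, aqueous DMSO, 90 °C) to 2-(benzyloxy)-4-methoxy-3,6-dimethylbenzoic acid F2. The acid is esterified with the non-chelated 4-OH of 10 (TFAA, toluene, rt) to the depside 2-bromo-3-formyl-5-hydroxy-4-(methoxycarbonyl)-6-methylphenyl 2-(benzyloxy)-4-methoxy-3,6-dimethylbenzoate F3. BCl3 (CH2Cl2, −78 °C) removes the benzyl ether next to the carbonyl and gives 2-bromo-3-formyl-5-hydroxy-4-(methoxycarbonyl)-6-methylphenyl 2-hydroxy-4-methoxy-3,6-dimethylbenzoate F4. An intramolecular Ullmann etherification (CuI, Cs2CO3, pyridine, 110 °C, high dilution) then closes the seven-membered ring to methyl 6-formyl-8-hydroxy-3-methoxy-1,4,9-trimethyl-11-oxo-11H-dibenzo[b,e][1,4]dioxepine-7-carboxylate F5. The formyl-assisted hydrolysis of its methyl ester (LiOH, 2 equiv, THF–H2O, 0 °C, then 1 M HCl) gives 21. A Smiles rearrangement of F4 at the ester-bearing carbon is the side reaction to watch in this fallback.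

Step 3 (halogenative aromatisation beside an acid-sensitive acetal; if the acetal is lost before the ring is aromatic, the dione could isomerise to a phthalide at the wrong oxidation level). The fallback sets out from commercial 12 and comes back at 11. It replaces de novo ring construction by benzylic functionalisation. Compound 12 is benzylated (BnBr, K2CO3, DMF, 60 °C) to methyl 2,4-bis(benzyloxy)-3,6-dimethylbenzoate F6. Lateral lithiation of the methyl group ortho to the ester (LDA, 2.2 equiv, THF, −78 °C) and C-nitrosation with isoamyl nitrite give methyl 2,4-bis(benzyloxy)-6-[(hydroxyimino)methyl]-3-methylbenzoate F7. Transoximation (50% aqueous glyoxylic acid, THF, rt) frees methyl 2,4-bis(benzyloxy)-6-formyl-3-methylbenzoate F8. Bromination at the only free ring position (NBS, MeCN, rt) gives 11.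

Step 15 (the lipase may not accept the crowded lactol, or may prefer the other enantiomer). The fallback sets out from 21 and comes back at 22. It replaces the enzymatic step by chemical acetylation and physical resolution. Compound 21 is acetylated at the lactol OH (Ac2O, 1.1 equiv, pyridine, CH2Cl2, 0 °C) to racemic 4-hydroxy-10-methoxy-5,8,11-trimethyl-3,7-dioxo-1H,3H,7H-isobenzofuro[4,5-b][1,4]benzodioxepin-1-yl acetate F9. Preparative SFC on an amylose tris(3,5-dimethylphenylcarbamate) phase separates 22 from the (1S)-acetate F10. F10 is returned to 21 with 2 M HCl–dioxane and recycled.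

Further compounds
F1 | step 9 | benzyl 2-(benzyloxy)-4-methoxy-3,6-dimethylbenzoate | COc1cc(C)c(C(=O)OCc2ccccc2)c(OCc2ccccc2)c1C
F2 | step 9 | 2-(benzyloxy)-4-methoxy-3,6-dimethylbenzoic acid | COc1cc(C)c(C(=O)O)c(OCc2ccccc2)c1C
F3 | step 9 | 2-bromo-3-formyl-5-hydroxy-4-(methoxycarbonyl)-6-methylphenyl 2-(benzyloxy)-4-methoxy-3,6-dimethylbenzoate | COc1cc(C)c(C(=O)Oc2c(C)c(O)c(C(=O)OC)c(C=O)c2Br)c(OCc2ccccc2)c1C
F4 | step 9 | 2-bromo-3-formyl-5-hydroxy-4-(methoxycarbonyl)-6-methylphenyl 2-hydroxy-4-methoxy-3,6-dimethylbenzoate | COc1cc(C)c(C(=O)Oc2c(C)c(O)c(C(=O)OC)c(C=O)c2Br)c(O)c1C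
F5 | step 9 | methyl 6-formyl-8-hydroxy-3-methoxy-1,4,9-trimethyl-11-oxo-11H-dibenzo[b,e][1,4]dioxepine-7-carboxylate | COc1cc(C)c2c(c1C)Oc1c(c(C)c(O)c(C(=O)OC)c1C=O)OC2=O
F6 | step 3 | methyl 2,4-bis(benzyloxy)-3,6-dimethylbenzoate | COC(=O)c1c(C)cc(OCc2ccccc2)c(C)c1OCc1ccccc1
F7 | step 3 | methyl 2,4-bis(benzyloxy)-6-[(hydroxyimino)methyl]-3-methylbenzoate (E/Z mixture) | COC(=O)c1c(C=NO)cc(OCc2ccccc2)c(C)c1OCc1ccccc1
F8 | step 3 | methyl 2,4-bis(benzyloxy)-6-formyl-3-methylbenzoate | COC(=O)c1c(C=O)cc(OCc2ccccc2)c(C)c1OCc1ccccc1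
F9 | step 15 | racemic 4-hydroxy-10-methoxy-5,8,11-trimethyl-3,7-dioxo-1H,3H,7H-isobenzofuro[4,5-b][1,4]benzodioxepin-1-yl acetate | COc1cc(C)c2c(c1C)Oc1c(c(C)c(O)c3c1C(OC(C)=O)OC3=O)OC2=O
F10 | step 15 | (1S)-4-hydroxy-10-methoxy-5,8,11-trimethyl-3,7-dioxo-1H,3H,7H-isobenzofuro[4,5-b][1,4]benzodioxepin-1-yl acetate | COc1cc(C)c2c(c1C)Oc1c(c(C)c(O)c3c1[C@@H](OC(C)=O)OC3=O)OC2=O
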